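**Plan**

Rings: A = 3-methoxyphenyl, B = trisubstituted phenol ring, C = para-disubstituted phenoxy ring (C1 bears O, C4 bears the chain), D = 3-hydroxyphenyl.
Cuts: (a) the CH2–CH2 bond between rings C and D, formed as a Wittig C=C. (b) Ring C at C1–C2 and C5–C6, which frees C1/C6 as an alkyne and C2–C5 as a pyrone diene. (c) The CH2–CH2 bond between rings A and B, again a Wittig C=C.
Enabling feature: ring C carries only the ether O at C1, a carbon chain at C4 para to it, and four C–H. The C3–C6 diene of a 5-carboxy-2-pyrone and an O-substituted terminal alkyne leave exactly this pattern after loss of CO2.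
Forward: the A–B bibenzyl is joined first and the ring B phenol oxygen is turned into an ethynyl ether. Ring C, the only ring made, is then built on that oxygen.
The ester is taken to the aldehyde, ring D is attached by a second Wittig reaction, and one hydrogenation ends the route.
Stereochemistry: the target has no stereocentre; the alkene geometries and the cycloadduct bridgeheads are transient.

Key step: step 6

Remark: both Wittig products are taken to be E/Z mixtures and are drawn without an alkene descriptor, because both isomers converge on reduction.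

**Step 1**
Reactants: 1 3-methoxybenzyl bromide
Product: 2 (3-methoxybenzyl)triphenylphosphonium bromide
Conditions: PPh3 (1.05 equiv), toluene, reflux; filter the salt
Reagents that add atoms: triphenylphosphine, c1ccc(cc1)P(c1ccccc1)c1ccccc1
Why: SN2 quaternisation of PPh3 by a primary benzylic bromide is the standard preparation of a benzylic Wittig salt, which should precipitate from toluene.

**Step 2**
Reactants: 2 (3-methoxybenzyl)triphenylphosphonium bromide; 3 4-benzyloxy-3-hydroxybenzaldehyde
Product: 5 2-benzyloxy-5-[2-(3-methoxyphenyl)ethenyl]phenol (E/Z mixture), via benzylidene phosphorane 4 (not isolated)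
Conditions: 2 (1.2 equiv), KOtBu (2.4 equiv), THF, 0 °C; then 3, 0 °C to rt; 1 M HCl quench
Reagents that add atoms: none
Why: Wittig olefination with a semi-stabilised benzylic ylide; the surplus base keeps the phenol as its potassium salt, whose oxygen is meta to the formyl group and so cannot deactivate it by conjugation, and the alkene geometry does not matter because step 3 erases it.

**Step 3**
Reactants: 5 2-benzyloxy-5-[2-(3-methoxyphenyl)ethenyl]phenol
Product: 6 2-benzyloxy-5-[2-(3-methoxyphenyl)ethyl]phenol
Conditions: TsNHNH2 (excess, in portions), NaOAc (buffer), THF/H2O, reflux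
Reagents that add atoms: none
Why: Diimide reduction transfers two hydrogens to the nonpolar stilbene C=C through a cyclic concerted transition state and, unlike hydrogenation over palladium, should leave the aryl benzyl ether untouched.

**Step 4**
Reactants: 6 2-benzyloxy-5-[2-(3-methoxyphenyl)ethyl]phenol; 7 trichloroethylene
Product: 9 1-benzyloxy-2-[(E)-1,2-dichloroethenyloxy]-4-[2-(3-methoxyphenyl)ethyl]benzene, via dichloroacetylene 8 (not isolated)
Conditions: K2CO3, DMF, 70 °C, closed vessel under N2
Reagents that add atoms: none
Why: O-Dichlorovinylation of a phenol by elimination–addition, in which K2CO3 takes HCl from 7 and the phenoxide adds anti across the transient dichloroacetylene 8 to give the E-configured 1,2-dichlorovinyl ether, a routine reaction of phenols including ortho-alkoxy ones.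

**Step 5**
Reactants: 9 1-benzyloxy-2-[(E)-1,2-dichloroethenyloxy]-4-[2-(3-methoxyphenyl)ethyl]benzene
Product: 12 1-benzyloxy-2-ethynyloxy-4-[2-(3-methoxyphenyl)ethyl]benzene, via chloroethynyl ether 10 (not isolated), via lithium acetylide 11 (not isolated)
Conditions: n-BuLi (2.3 equiv), Et2O, −78 to −40 °C; H2O quench at −78 °C; quick filtration through basic alumina; used at once as a toluene solution
Reagents that add atoms: none
Why: Standard conversion of a 1,2-dichlorovinyl ether into a terminal ynol ether (vinylic deprotonation and loss of LiCl to 10, chlorine–lithium exchange to 11, protonation), all of which should outrun benzylic or ortho lithiation of the benzyl ether at −78 °C.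

**Step 6**
Reactants: 12 1-benzyloxy-2-ethynyloxy-4-[2-(3-methoxyphenyl)ethyl]benzene; 13 methyl coumalate (methyl 2-oxo-2H-pyran-5-carboxylate)
Product: 15 methyl 4-{2-benzyloxy-5-[2-(3-methoxyphenyl)ethyl]phenoxy}benzoate, via bicyclic lactone 14 (not isolated)
Conditions: 13 (2 equiv), BHT (cat.), dry toluene, 100–110 °C, N2; 12 added slowly by syringe pump
Reagents that add atoms: none
Why: Proposed new method: the electron-poor diene of 13 (pyrone C3=C4–C5=C6, its LUMO lowered by the lactone carbonyl and the C5 ester) should take up the electron-rich triple bond of 12 in a concerted but asynchronous inverse-electron-demand Diels–Alder reaction to give the 2-oxabicyclo[2.2.2]octadienone 14, whose O1–C2 bridge then leaves as CO2 in a retro-[4+2] step at the same temperature, so ring C appears at the arene oxidation level without an oxidant. The closest known reaction type is the cycloaddition/decarboxylation of methyl coumalate with ketene acetals, enol ethers, ynamines and simple alkynes to para-substituted benzoates, whereas an aryl ethynyl ether has not been shown as the two-carbon partner. Ring C is closed by intermolecular [4+2] annulation of four pyrone carbons with two alkyne carbons, the new bonds being pyrone C6 to the terminal CH and pyrone C3 to the oxygen-bearing alkyne carbon. The two bridgehead stereocentres of 14 vanish on aromatisation, so no stereocontrol is needed. The step needs para over meta regioselectivity, which polarity matching should secure: oxygen donation puts the largest HOMO coefficient on the terminal alkyne carbon, and pyrone C6, β to the ester and at the end of the dienoate, is the most electrophilic diene terminus. The arenes, ethers and saturated tether of 12 are inert to 13, an O-aryl group offers no β C–H for the retro-ene collapse to a ketene that limits alkyl ynol ethers on heating, and slow addition keeps the ynol ether dilute so that oligomerisation is held back.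

**Step 7**
Reactants: 15 methyl 4-{2-benzyloxy-5-[2-(3-methoxyphenyl)ethyl]phenoxy}benzoate
Product: 16 (4-{2-benzyloxy-5-[2-(3-methoxyphenyl)ethyl]phenoxy}phenyl)methanol
Conditions: LiAlH4, THF, 0 °C to rt; H2O/aq NaOH work-up
Reagents that add atoms: none
Why: Hydride reduction of an aromatic methyl ester to the benzylic alcohol, with the aryl, benzyl and methyl ethers inert to LiAlH4.

**Step 8**
Reactants: 16 (4-{2-benzyloxy-5-[2-(3-methoxyphenyl)ethyl]phenoxy}phenyl)methanol
Product: 17 4-{2-benzyloxy-5-[2-(3-methoxyphenyl)ethyl]phenoxy}benzaldehyde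
Conditions: activated MnO2 (excess), CH2Cl2, rt
Reagents that add atoms: none
Why: Heterogeneous MnO2 oxidation is selective for benzylic alcohols and stops at the aldehyde.

**Step 9**
Reactants: 18 3-benzyloxybenzyl bromide
Product: 19 (3-benzyloxybenzyl)triphenylphosphonium bromide
Conditions: PPh3 (1.05 equiv), toluene, reflux; filter the salt
Reagents that add atoms: triphenylphosphine, c1ccc(cc1)P(c1ccccc1)c1ccccc1
Why: SN2 quaternisation of PPh3 by a primary benzylic bromide, as in step 1, with the benzyl ether a spectator.

**Step 10**
Reactants: 17 4-{2-benzyloxy-5-[2-(3-methoxyphenyl)ethyl]phenoxy}benzaldehyde; 19 (3-benzyloxybenzyl)triphenylphosphonium bromide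
Product: 21 1-benzyloxy-2-{4-[2-(3-benzyloxyphenyl)ethenyl]phenoxy}-4-[2-(3-methoxyphenyl)ethyl]benzene (E/Z mixture), via benzylidene phosphorane 20 (not isolated)
Conditions: 19 (1.3 equiv), KOtBu (1.2 equiv), THF, 0 °C; then 17, 0 °C to rt
Reagents that add atoms: none
Why: Wittig olefination of an unhindered aromatic aldehyde with a semi-stabilised benzylic ylide, the usual way to set up a bibenzyl bridge, with the E/Z outcome irrelevant because step 11 saturates the alkene.

**Step 11**
Reactants: 21 1-benzyloxy-2-{4-[2-(3-benzyloxyphenyl)ethenyl]phenoxy}-4-[2-(3-methoxyphenyl)ethyl]benzene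
Product: 23 2-{4-[2-(3-hydroxyphenyl)ethyl]phenoxy}-4-[2-(3-methoxyphenyl)ethyl]phenol (CNP0225725.0), via saturated dibenzyl ether 22 (not isolated)
Conditions: H2 (1 atm), 10% Pd/C, EtOAc/MeOH, rt
Reagents that add atoms: none
Why: Catalytic hydrogenation over Pd/C first saturates the stilbene C=C (22) and then cleaves both aryl benzyl ethers by hydrogenolysis, while the diaryl ether and the methyl ether are stable under these conditions.

**Compound list**

1 | 3-methoxybenzyl bromide | COc1cccc(CBr)c1 | starting material
2 | (3-methoxybenzyl)triphenylphosphonium bromide | COc1cccc(C[P+](c2ccccc2)(c2ccccc2)c2ccccc2)c1.[Br-] | intermediate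
3 | 4-benzyloxy-3-hydroxybenzaldehyde | O=Cc1ccc(OCc2ccccc2)c(O)c1 | starting material
4 | (3-methoxybenzylidene)triphenylphosphorane | COc1cccc(C=P(c2ccccc2)(c2ccccc2)c2ccccc2)c1 | intermediate
5 | 2-benzyloxy-5-[2-(3-methoxyphenyl)ethenyl]phenol (E/Z mixture) | COc1cccc(C=Cc2ccc(OCc3ccccc3)c(O)c2)c1 | intermediate
6 | 2-benzyloxy-5-[2-(3-methoxyphenyl)ethyl]phenol | COc1cccc(CCc2ccc(OCc3ccccc3)c(O)c2)c1 | intermediate
7 | trichloroethylene | ClC=C(Cl)Cl | starting material
8 | dichloroacetylene | ClC#CCl | intermediate
9 | 1-benzyloxy-2-[(E)-1,2-dichloroethenyloxy]-4-[2-(3-methoxyphenyl)ethyl]benzene | COc1cccc(CCc2ccc(OCc3ccccc3)c(O/C(Cl)=C\Cl)c2)c1 | intermediate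
10 | 1-benzyloxy-2-(chloroethynyloxy)-4-[2-(3-methoxyphenyl)ethyl]benzene | COc1cccc(CCc2ccc(OCc3ccccc3)c(OC#CCl)c2)c1 | intermediate
11 | lithium 2-{2-benzyloxy-5-[2-(3-methoxyphenyl)ethyl]phenoxy}acetylide | COc1cccc(CCc2ccc(OCc3ccccc3)c(OC#C[Li])c2)c1 | intermediate
12 | 1-benzyloxy-2-ethynyloxy-4-[2-(3-methoxyphenyl)ethyl]benzene | C#COc1cc(CCc2cccc(OC)c2)ccc1OCc1ccccc1 | intermediate
13 | methyl coumalate (methyl 2-oxo-2H-pyran-5-carboxylate) | COC(=O)C1=COC(=O)C=C1 | starting material
14 | methyl 8-{2-benzyloxy-5-[2-(3-methoxyphenyl)ethyl]phenoxy}-3-oxo-2-oxabicyclo[2.2.2]octa-5,7-diene-6-carboxylate (racemic) | COC(=O)C1=CC2C(=O)OC1C=C2Oc1cc(CCc2cccc(OC)c2)ccc1OCc1ccccc1 | intermediate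
15 | methyl 4-{2-benzyloxy-5-[2-(3-methoxyphenyl)ethyl]phenoxy}benzoate | COC(=O)c1ccc(Oc2cc(CCc3cccc(OC)c3)ccc2OCc2ccccc2)cc1 | intermediate
16 | (4-{2-benzyloxy-5-[2-(3-methoxyphenyl)ethyl]phenoxy}phenyl)methanol | OCc1ccc(Oc2cc(CCc3cccc(OC)c3)ccc2OCc2ccccc2)cc1 | intermediate
17 | 4-{2-benzyloxy-5-[2-(3-methoxyphenyl)ethyl]phenoxy}benzaldehyde | O=Cc1ccc(Oc2cc(CCc3cccc(OC)c3)ccc2OCc2ccccc2)cc1 | intermediate
18 | 3-benzyloxybenzyl bromide | BrCc1cccc(OCc2ccccc2)c1 | starting material
19 | (3-benzyloxybenzyl)triphenylphosphonium bromide | [Br-].c1ccc(COc2cccc(C[P+](c3ccccc3)(c3ccccc3)c3ccccc3)c2)cc1 | intermediate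
20 | (3-benzyloxybenzylidene)triphenylphosphorane | c1ccc(COc2cccc(C=P(c3ccccc3)(c3ccccc3)c3ccccc3)c2)cc1 | intermediate
21 | 1-benzyloxy-2-{4-[2-(3-benzyloxyphenyl)ethenyl]phenoxy}-4-[2-(3-methoxyphenyl)ethyl]benzene (E/Z mixture) | COc1cccc(CCc2ccc(OCc3ccccc3)c(Oc3ccc(C=Cc4cccc(OCc5ccccc5)c4)cc3)c2)c1 | intermediate
22 | 1-benzyloxy-2-{4-[2-(3-benzyloxyphenyl)ethyl]phenoxy}-4-[2-(3-methoxyphenyl)ethyl]benzene | COc1cccc(CCc2ccc(OCc3ccccc3)c(Oc3ccc(CCc4cccc(OCc5ccccc5)c4)cc3)c2)c1 | intermediate
23 | 2-{4-[2-(3-hydroxyphenyl)ethyl]phenoxy}-4-[2-(3-methoxyphenyl)ethyl]phenol (CNP0225725.0) | COc1cccc(CCc2ccc(O)c(Oc3ccc(CCc4cccc(O)c4)cc3)c2)c1 | target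

**Step count**

- Total step count: 11.
- Longest linear sequence: 10 (steps 1–8, 10 and 11). Step 9 is a one-step side branch.

**Steps most likely to fail**

1. Step 6, the step that bears the label.
   - Risk: thermal oligomerisation or adventitious hydration of the ynol ether may overtake the cycloaddition. The pyrone may also dimerise, or para regiocontrol may be incomplete.
   - Fallback: form the ring B–O–ring C ether bond instead of building ring C. It sets out from phenol 6, which undergoes nucleophilic aromatic substitution on commercial 4-fluorobenzaldehyde (O=Cc1ccc(F)cc1; K2CO3, DMF, 130–150 °C). This is a standard diaryl ether synthesis with para-formyl activation. It comes back to the route at aldehyde 17 and bypasses steps 4–8. No compound outside the list is made (F0).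

2. Step 5.
   - Risk: the terminal ynol ether may be lost through hydration or oligomerisation during quench, concentration and filtration.
   - Fallback: protect the alkyne terminus in the flask. It sets out from 9, which is lithiated as before, and acetylide 11 is trapped with Me3SiCl at −78 °C. This gives 1-benzyloxy-4-[2-(3-methoxyphenyl)ethyl]-2-[(trimethylsilyl)ethynyloxy]benzene F1, which should tolerate chromatography and storage. The silyl group is removed with Bu4NF (THF, −20 °C) directly before the cycloaddition, and the fallback comes back to the route at 12.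

3. Step 2.
   - Risk: olefination may be slow or incomplete because the potassium phenoxide dissolves poorly and consumes part of the ylide.
   - Fallback: reorder the sequence so that the dichlorovinyl group also masks the phenol. It sets out from 3, which reacts with 7 (K2CO3, DMF, 70 °C, via 8) to give 4-benzyloxy-3-[(E)-1,2-dichloroethenyloxy]benzaldehyde F2. Ylide 4 is made from 2 with one equivalent of KOtBu so that no free base remains. It converts F2 into 1-benzyloxy-2-[(E)-1,2-dichloroethenyloxy]-4-[2-(3-methoxyphenyl)ethenyl]benzene F3 (E/Z mixture at the stilbene). Diimide (TsNHNH2, NaOAc, THF/H2O, reflux) should then reduce the stilbene and spare the chlorinated, trisubstituted enol ether. The fallback comes back to the route at 9.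

**Further compounds**

F0 | step 6 | none | none
F1 | step 5 | 1-benzyloxy-4-[2-(3-methoxyphenyl)ethyl]-2-[(trimethylsilyl)ethynyloxy]benzene | COc1cccc(CCc2ccc(OCc3ccccc3)c(OC#C[Si](C)(C)C)c2)c1
F2 | step 2 | 4-benzyloxy-3-[(E)-1,2-dichloroethenyloxy]benzaldehyde | O=Cc1ccc(OCc2ccccc2)c(O/C(Cl)=C\Cl)c1
F3 | step 2 | 1-benzyloxy-2-[(E)-1,2-dichloroethenyloxy]-4-[2-(3-methoxyphenyl)ethenyl]benzene (E/Z mixture at the stilbene) | COc1cccc(C=Cc2ccc(OCc3ccccc3)c(O/C(Cl)=C\Cl)c2)c1
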